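- The electrophile cannot keep its opening slope. The first readings of ash and cedar lose on average 0.720 min⁻¹ of the charge, a pace that takes the electrophile to zero after 1.39 min, yet at 1.50 min ash still holds 38% and cedar 40%.

in all of them: electrophile 0.050 M
- ash: nucleophile 1.5 equiv; free base 1 equiv; protic impurity 0.025 M; run made earlier
- cedar: nucleophile 1.5 equiv; free base 4.2 equiv; protic impurity 0.025 M; run made earlier
- winter: nucleophile 1.50 equiv; free base 3.00 equiv; protic impurity 0.0250 M; time 8.0 min
- midnight: nucleophile 1.50 equiv; free base 1.50 equiv; protic impurity 0.0250 M; time 8.0 min
- autumn: nucleophile 1.50 equiv; free base 6.00 equiv; protic impurity 0.0250 M; time 8.0 min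

| run | time / min | electrophile / % | target / % |
|---|---|---|---|
| ash | 0.500 | 66 | 29 |
| ash | 1.00 | 47 | 45 |
| ash | 1.50 | 38 | 47 |
| ash | 2.50 | 25 | 58 |
| ash | 3.00 | 20 | 62 |
| ash | 4.00 | 16 | 63 |
| cedar | 0.500 | 62 | 27 |
| cedar | 1.00 | 47 | 42 |
| cedar | 1.50 | 40 | 52 |
| cedar | 2.50 | 27 | 60 |
| cedar | 3.00 | 24 | 64 |
| cedar | 4.00 | 25 | 65 |

(scatter of a reading: 2 percentage points)



- part of the electrophile that has reacted at the end, winter
- part of the electrophile that has reacted at the end, midnight
- part of the electrophile that has reacted at the end, autumn
- what raising the equivalents of free base from its lowest to its highest value here does to the part of the electrophile that has reacted (changes below 5 percentage points count as none) (no change / it rises / it falls)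

- A slope that shrinks as the electrophile goes suggests second-order decay. With x the fraction of charged electrophile left, the reciprocal of x climbs from 1 at a steady pace s per minute. Read at 3.00 min and averaged over ash and cedar, this reciprocal slope is 1.19 min⁻¹.
- Ash and cedar differ in free base, 1 equiv against 4.2 equiv, yet both read 47% at 1.00 min. This reckoning therefore uses one s for winter, midnight and autumn, and it sets aside the gap of 9 percentage points at 4.00 min as a single pair of readings, each with a scatter of 2 points.
- The curve drawn from s has no sharp knee. It passes x = 0.5 at 0.840 min and reaches 25.2% at 2.50 min, where ash reads 25% and cedar 27%. It then flattens towards zero and stands at 9.51% at 8.0 min, so this reckoning gives 90.5% reacted in each flask, with no change.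
- The forecast differs: 87% for midnight, 80% for winter, 75% for autumn, so it falls. Its ground is that “low base seems to allow a slow side drain of electrophile, while high base suppresses it or kills the remaining reagent”.
- The flasks give 91.2% for midnight, 91.3% for winter and 91.6% for autumn: no change, a shift of 0.36 points. The 8.67% of electrophile left in winter corresponds to s = 1.32 min⁻¹.

    acid set free → by-product carried off (k = 0.0330 s⁻¹)
    electrophile + protic impurity → quenched substrate (k = 0.0810 M⁻¹ s⁻¹)
    acid set free + free base ⇌ salt of the base (K = 20.0 M⁻¹, k = 5.70 M⁻¹ s⁻¹)
    nucleophile + acid set free ⇌ protonated nucleophile, settled at all times (K = 15000 M⁻¹)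
    electrophile + nucleophile → acid set free + target (k = 0.220 M⁻¹ s⁻¹)

- In winter, acid set free and free base relax, by their own step, with a half-life of 0.610 s at 8.00 min, far shorter than the 1.3 min half-life of electrophile by its step with nucleophile at 0.652 min. Yet in winter at 8.00 min the salt of the base stands at 8.68 × 10⁻⁴ M, less than the 0.0319 M of protonated nucleophile.
- For a neighbour of winter charged with 0.380 equiv of nucleophile, the reckoning scales s in proportion to that charge, to 0.303 min⁻¹, and so estimates 70.8% reacted. That neighbour gives 57.5%, with 42.5% of the electrophile left.

The numbers in the tables are simulated on assumed constants; the scatter is artificial.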